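**Retrosynthetic overview**
1. Target 29 comes from macrocycle 27 by desilylation and C13 acetylation. The ten-membered carbocycle is closed last at C5=C6, by intramolecular vinylogous Mukaiyama condensation of the butenolide onto a C5 dimethyl acetal (24 → 27).
2. The 1,4-epoxy bridge (2,3-dihydrofuran) is made just before that, by Au-catalysed 5-endo-dig cyclisation of the C4–OH onto the C1≡C2 alkyne (23 → 24).
3. C7–C8 is formed by NHK union of West aldehyde 11 (C1–C5, C8–C10, C14, C15) with East β-iodobutenolide 19 (C6, C7, C11–C13). C8 is then set by oxidation and CBS reduction.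
4. 11 comes from acetylide 7 plus epoxide 3 (C2–C3 bond), both made from (R)-2-methylglycidol, which supplies the C10 and C4 stereocentres. 19 comes from propargyl alcohol by Tsuji carbonylation and allenoic acid iodolactonisation.
5. Ring order: butenolide (in 19), then dihydrofuran, then ten-membered ring.

Assumption: atoms carry germacranolide numbers (C1=C2 enol ether, C4 quaternary ether carbon, C5=C6 enol-lactone alkene, C7=C11 butenolide alkene, C8 CHOAc, C10 carbinol, C12 lactone C=O, C13 CH2OAc); the SMILES is read as 4S,8S,10S with a 5E alkene (C4 and C7 cis).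

**Fragment A (C3–C5, C15)**

Step 1
Reactants: 1 (R)-2-methylglycidol
Product: 2 (S)-2-methyloxirane-2-carbaldehyde
Conditions: TEMPO (10 mol %), PhI(OAc)2 (1.1 equiv), CH2Cl2, 0 °C → rt; used as solution
Reagents that add atoms: none
Why: TEMPO/PhI(OAc)2 oxidation takes the primary alcohol to the aldehyde without opening the epoxide, and the quaternary stereocentre (future C4) cannot enolise.

Step 2
Reactants: 2 (S)-2-methyloxirane-2-carbaldehyde
Product: 3 (S)-2-(dimethoxymethyl)-2-methyloxirane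
Conditions: HC(OMe)3, MeOH, PPTS (5 mol %), 0 °C → rt; Et3N quench
Reagents that add atoms: trimethyl orthoformate, COC(OC)OC; methanol, CO
Why: Mild acid-catalysed acetalisation masks C5 as the dimethyl acetal used later as oxocarbenium precursor; the electron-poor epoxide tolerates PPTS.

**Fragment B (C1, C2, C8–C10, C14)**

Step 3
Reactants: 1 (R)-2-methylglycidol
Product: 4 (S)-2-methylpent-4-ene-1,2-diol
Conditions: vinylMgBr (3 equiv), CuI (10 mol %), THF, −30 → 0 °C; aq. NH4Cl
Reagents that add atoms: vinylmagnesium bromide, C=C[Mg]Br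
Why: Cu-catalysed Grignard opening of the epoxide at its CH2 (SN2) adds C8 and leaves the tertiary C–O stereocentre (future C10) untouched.

Step 4
Reactants: 4 (S)-2-methylpent-4-ene-1,2-diol
Product: 5 (S)-2-methyl-1,2-bis(triethylsilyloxy)pent-4-ene
Conditions: TESOTf (2.4 equiv), 2,6-lutidine, CH2Cl2, −78 → 0 °C
Reagents that add atoms: triethylsilyl triflate, CC[Si](CC)(CC)OS(=O)(=O)C(F)(F)F
Why: Silyl triflate/lutidine silylation protects both hydroxyls, including the hindered tertiary one.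

Step 5
Reactants: 5 (S)-2-methyl-1,2-bis(triethylsilyloxy)pent-4-ene
Product: 6 (S)-2-methyl-2-(triethylsilyloxy)pent-4-enal
Conditions: (COCl)2, DMSO, CH2Cl2, −78 → −30 °C; Et3N, −78 → 0 °C
Reagents that add atoms: none
Why: Under Swern conditions a primary TES ether is cleaved and oxidised directly to the aldehyde while the tertiary TES ether is inert (desilylative Swern oxidation).

Step 6
Reactants: 6 (S)-2-methyl-2-(triethylsilyloxy)pent-4-enal
Product: 7 (S)-triethyl[(3-methylhex-5-en-1-yn-3-yl)oxy]silane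
Conditions: dimethyl (1-diazo-2-oxopropyl)phosphonate, K2CO3, MeOH, 0 °C → rt
Reagents that add atoms: dimethyl (1-diazo-2-oxopropyl)phosphonate, COP(=O)(OC)C(=[N+]=[N-])C(C)=O
Why: Ohira–Bestmann (Seyferth–Gilbert) homologation of the non-enolisable α-silyloxy aldehyde gives the terminal alkyne without risk to the quaternary centre.

**West fragment**

Step 7
Reactants: 7 (S)-triethyl[(3-methylhex-5-en-1-yn-3-yl)oxy]silane; 3 (S)-2-(dimethoxymethyl)-2-methyloxirane
Product: 9 (2S,6S)-1,1-dimethoxy-2,6-dimethyl-6-(triethylsilyloxy)non-8-en-4-yn-2-ol, via lithium acetylide 8 (not isolated)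
Conditions: n-BuLi, THF, −78 °C; then 3, DMPU, −78 → 45 °C; aq. NH4Cl
Reagents that add atoms: none
Why: SN2 opening of the 2,2-disubstituted epoxide at its CH2 by the acetylide forms C2–C3; the C4–O bond is not broken, so both stereocentres are retained.

Step 8
Reactants: 9 (2S,6S)-1,1-dimethoxy-2,6-dimethyl-6-(triethylsilyloxy)non-8-en-4-yn-2-ol
Product: 11 (3S,7S)-7-hydroxy-8,8-dimethoxy-3,7-dimethyl-3-(triethylsilyloxy)oct-4-ynal, via triol 10 (not isolated)
Conditions: OsO4 (2 mol %), NaIO4 (4 equiv), 2,6-lutidine, dioxane/H2O 3:1, rt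
Reagents that add atoms: osmium tetroxide, O=[Os](=O)(=O)=O; sodium periodate, [Na+].[O-]I(=O)(=O)=O
Why: Lemieux–Johnson cleavage is selective for the terminal alkene over the internal alkyne and unmasks the C8 aldehyde.

**East fragment (C6, C7, C11–C13)**

Step 9
Reactants: 12 propargyl alcohol
Product: 13 tert-butyldimethyl(prop-2-yn-1-yloxy)silane
Conditions: TBSCl, imidazole, CH2Cl2, 0 °C → rt
Reagents that add atoms: tert-butyldimethylsilyl chloride, CC(C)(C)[Si](C)(C)Cl
Why: Standard silylation protects the future C13 oxygen.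

Step 10
Reactants: 13 tert-butyldimethyl(prop-2-yn-1-yloxy)silane
Product: 15 4-(tert-butyldimethylsilyloxy)but-2-yn-1-ol, via lithium acetylide 14 (not isolated)
Conditions: n-BuLi, THF, −78 °C; (CH2O)n, −78 °C → rt; aq. NH4Cl
Reagents that add atoms: formaldehyde (as paraformaldehyde), C=O
Why: Acetylide addition to formaldehyde adds C6 as a propargylic alcohol.

Step 11
Reactants: 15 4-(tert-butyldimethylsilyloxy)but-2-yn-1-ol
Product: 16 4-(tert-butyldimethylsilyloxy)but-2-yn-1-yl methyl carbonate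
Conditions: ClCO2Me, pyridine, CH2Cl2, 0 °C
Reagents that add atoms: methyl chloroformate, COC(=O)Cl
Why: Acylation gives the propargylic carbonate needed as leaving group for Pd.

Step 12
Reactants: 16 4-(tert-butyldimethylsilyloxy)but-2-yn-1-yl methyl carbonate
Product: 17 methyl 2-[(tert-butyldimethylsilyloxy)methyl]buta-2,3-dienoate
Conditions: Pd(OAc)2 (2 mol %), PPh3 (8 mol %), CO (10 atm), MeOH, 40 °C
Reagents that add atoms: carbon monoxide, [C-]#[O+]
Why: Tsuji carbonylation: SN2′ oxidative addition gives an allenyl-Pd species that inserts CO and is trapped by the liberated methoxide, putting C12 on C11.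

Step 13
Reactants: 17 methyl 2-[(tert-butyldimethylsilyloxy)methyl]buta-2,3-dienoate
Product: 18 2-[(tert-butyldimethylsilyloxy)methyl]buta-2,3-dienoic acid
Conditions: LiOH·H2O, THF/H2O, 0 °C; 1 M HCl to pH 3, 0 °C
Reagents that add atoms: lithium hydroxide, [Li+].[OH-]
Why: Mild saponification gives the 2,3-allenoic acid without isomerising the allene.

Step 14
Reactants: 18 2-[(tert-butyldimethylsilyloxy)methyl]buta-2,3-dienoic acid
Product: 19 3-[(tert-butyldimethylsilyloxy)methyl]-4-iodofuran-2(5H)-one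
Conditions: I2 (2 equiv), NaHCO3, MeCN, 0 °C → rt, dark
Reagents that add atoms: iodine, II
Why: Iodolactonisation of a 2,3-allenoic acid: iodonium formation on the terminal C=C and carboxylate attack at CH2 give the β-iodobutenolide.

**Union and endgame**

Step 15
Reactants: 11 (3S,7S)-7-hydroxy-8,8-dimethoxy-3,7-dimethyl-3-(triethylsilyloxy)oct-4-ynal; 19 3-[(tert-butyldimethylsilyloxy)methyl]-4-iodofuran-2(5H)-one
Product: 20 4-[(3S,7S)-1,7-dihydroxy-8,8-dimethoxy-3,7-dimethyl-3-(triethylsilyloxy)oct-4-yn-1-yl]-3-[(tert-butyldimethylsilyloxy)methyl]furan-2(5H)-one (both C8 epimers)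
Conditions: CrCl2 (6 equiv), NiCl2 (2 mol %), degassed DMF, rt
Reagents that add atoms: none
Why: Nozaki–Hiyama–Kishi coupling: the Ni-generated alkenylchromium(III) adds chemoselectively to the aldehyde (lactone, acetal, alkyne and free tertiary OH tolerated) to form C7–C8; the epimers converge in steps 16–17.

Step 16
Reactants: 20 NHK carbinol (C8 epimers)
Product: 21 4-[(3S,7S)-7-hydroxy-8,8-dimethoxy-3,7-dimethyl-3-(triethylsilyloxy)oct-4-ynoyl]-3-[(tert-butyldimethylsilyloxy)methyl]furan-2(5H)-one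
Conditions: Dess–Martin periodinane, NaHCO3, CH2Cl2, 0 °C → rt
Reagents that add atoms: none
Why: Dess–Martin oxidation of the only oxidisable (secondary) alcohol gives the C8 ketone; tertiary OH, acetal and silyl ethers are inert.

Step 17
Reactants: 21 C8 ketone
Product: 22 4-[(1S,3S,7S)-1,7-dihydroxy-8,8-dimethoxy-3,7-dimethyl-3-(triethylsilyloxy)oct-4-yn-1-yl]-3-[(tert-butyldimethylsilyloxy)methyl]furan-2(5H)-one
Conditions: (R)-Me-CBS (0.5 equiv), catecholborane (2.5 equiv), toluene, −78 °C; MeOH, pH 7 buffer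
Reagents that add atoms: none
Why: Corey–Bakshi–Shibata reduction: the (R)-oxazaborolidine treats the sp2 butenolide carbon as the large group and the CH2 as the small one, giving the (8S)-alcohol by reagent control (1,2-reduction of the enone).

Step 18
Reactants: 22 (8S)-alcohol
Product: 23 (1S,3S,7S)-1-{4-[(tert-butyldimethylsilyloxy)methyl]-5-oxo-2,5-dihydrofuran-3-yl}-7-hydroxy-8,8-dimethoxy-3,7-dimethyl-3-(triethylsilyloxy)oct-4-yn-1-yl acetate
Conditions: Ac2O (1.5 equiv), pyridine, DMAP (5 mol %), CH2Cl2, 0 °C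
Reagents that add atoms: acetic anhydride, CC(=O)OC(C)=O
Why: Acylation installs the C8 acetate of the target on the secondary alcohol only; this also stops C8–OH from competing in step 19.

Step 19
Reactants: 23 C8 acetate
Product: 24 (1S,3S)-1-{4-[(tert-butyldimethylsilyloxy)methyl]-5-oxo-2,5-dihydrofuran-3-yl}-3-[(5S)-5-(dimethoxymethyl)-5-methyl-4,5-dihydrofuran-2-yl]-3-(triethylsilyloxy)butyl acetate
Conditions: Ph3PAuNTf2 (3 mol %), CH2Cl2, 4 Å MS, 0 °C → rt; Et3N quench
Reagents that add atoms: none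
Why: Au(I)-catalysed 5-endo-dig hydroalkoxylation (cycloisomerisation, no by-product) of the homopropargylic tertiary alcohol gives the 2,3-dihydrofuran with the C1=C2 enol ether; no stereocentre is touched.

Step 20
Reactants: 24 dihydrofuran acetal
Product: 27 (4S,8S,10S,5E)-8-acetoxy-13-(tert-butyldimethylsilyloxy)-10-(triethylsilyloxy)-1,4-epoxygermacra-1,5,7(11)-trien-12,6-olide, via silyloxyfuran 25 (not isolated), via methoxy adduct 26 (not isolated)
Conditions: 24 added slowly to TMSOTf (3 equiv), i-Pr2NEt (2 equiv), CH2Cl2 (1 mM), −20 → 0 °C; then DBU, rt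
Reagents that add atoms: none
Why: Intramolecular vinylogous Mukaiyama reaction of the in situ 2-silyloxyfuran (γ-carbon C6) with the oxocarbenium ion from the acetal closes the ring at C5–C6, and DBU eliminates methanol (E1cB); the ring allows only the 5E alkene.

Step 21
Reactants: 27 protected macrocycle
Product: 28 (4S,8S,10S,5E)-8-acetoxy-10,13-dihydroxy-1,4-epoxygermacra-1,5,7(11)-trien-12,6-olide
Conditions: TBAF (3 equiv), AcOH (3 equiv), THF, 0 °C → rt
Reagents that add atoms: none
Why: Buffered fluoride cleaves the primary TBS and tertiary TES ethers without harming the enol ether, enol lactone or acetate.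

Step 22
Reactants: 28 diol
Product: 29 (4S,8S,10S,5E)-8,13-diacetoxy-10-hydroxy-1,4-epoxygermacra-1,5,7(11)-trien-12,6-olide (target)
Conditions: Ac2O (1.3 equiv), pyridine, CH2Cl2, 0 °C
Reagents that add atoms: acetic anhydride, CC(=O)OC(C)=O
Why: Ac2O/pyridine acetylates only the primary allylic C13–OH; the tertiary C10–OH does not react under these conditions.

**Compound list**
1 | (R)-2-methylglycidol | OC[C@]1(C)CO1 | starting material
2 | (S)-2-methyloxirane-2-carbaldehyde | O=C[C@]1(C)CO1 | intermediate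
3 | (S)-2-(dimethoxymethyl)-2-methyloxirane | COC(OC)[C@]1(C)CO1 | intermediate
4 | (S)-2-methylpent-4-ene-1,2-diol | OC[C@](O)(C)CC=C | intermediate
5 | (S)-2-methyl-1,2-bis(triethylsilyloxy)pent-4-ene | CC[Si](CC)(CC)OC[C@](O[Si](CC)(CC)CC)(C)CC=C | intermediate
6 | (S)-2-methyl-2-(triethylsilyloxy)pent-4-enal | O=C[C@](O[Si](CC)(CC)CC)(C)CC=C | intermediate
7 | (S)-triethyl[(3-methylhex-5-en-1-yn-3-yl)oxy]silane | C#C[C@@](C)(O[Si](CC)(CC)CC)CC=C | intermediate
8 | lithium acetylide of 7 (not isolated) | [Li]C#C[C@@](C)(O[Si](CC)(CC)CC)CC=C | intermediate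
9 | (2S,6S)-1,1-dimethoxy-2,6-dimethyl-6-(triethylsilyloxy)non-8-en-4-yn-2-ol | COC(OC)[C@@](C)(O)CC#C[C@@](C)(O[Si](CC)(CC)CC)CC=C | intermediate
10 | (2S,6S)-1,1-dimethoxy-2,6-dimethyl-6-(triethylsilyloxy)non-4-yne-2,8,9-triol, C8 epimers (not isolated) | COC(OC)[C@@](C)(O)CC#C[C@@](C)(O[Si](CC)(CC)CC)CC(O)CO | intermediate
11 | (3S,7S)-7-hydroxy-8,8-dimethoxy-3,7-dimethyl-3-(triethylsilyloxy)oct-4-ynal | COC(OC)[C@@](C)(O)CC#C[C@@](C)(O[Si](CC)(CC)CC)CC=O | intermediate
12 | propargyl alcohol | C#CCO | starting material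
13 | tert-butyldimethyl(prop-2-yn-1-yloxy)silane | C#CCO[Si](C)(C)C(C)(C)C | intermediate
14 | lithium acetylide of 13 (not isolated) | [Li]C#CCO[Si](C)(C)C(C)(C)C | intermediate
15 | 4-(tert-butyldimethylsilyloxy)but-2-yn-1-ol | OCC#CCO[Si](C)(C)C(C)(C)C | intermediate
16 | 4-(tert-butyldimethylsilyloxy)but-2-yn-1-yl methyl carbonate | COC(=O)OCC#CCO[Si](C)(C)C(C)(C)C | intermediate
17 | methyl 2-[(tert-butyldimethylsilyloxy)methyl]buta-2,3-dienoate | C=C=C(CO[Si](C)(C)C(C)(C)C)C(=O)OC | intermediate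
18 | 2-[(tert-butyldimethylsilyloxy)methyl]buta-2,3-dienoic acid | C=C=C(CO[Si](C)(C)C(C)(C)C)C(=O)O | intermediate
19 | 3-[(tert-butyldimethylsilyloxy)methyl]-4-iodofuran-2(5H)-one | O=C1OCC(I)=C1CO[Si](C)(C)C(C)(C)C | intermediate
20 | NHK carbinol, both C8 epimers | COC(OC)[C@@](C)(O)CC#C[C@@](C)(O[Si](CC)(CC)CC)CC(O)C1=C(CO[Si](C)(C)C(C)(C)C)C(=O)OC1 | intermediate
21 | C8 ketone | COC(OC)[C@@](C)(O)CC#C[C@@](C)(O[Si](CC)(CC)CC)CC(=O)C1=C(CO[Si](C)(C)C(C)(C)C)C(=O)OC1 | intermediate
22 | (8S)-alcohol | COC(OC)[C@@](C)(O)CC#C[C@@](C)(O[Si](CC)(CC)CC)C[C@H](O)C1=C(CO[Si](C)(C)C(C)(C)C)C(=O)OC1 | intermediate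
23 | (8S)-acetate | COC(OC)[C@@](C)(O)CC#C[C@@](C)(O[Si](CC)(CC)CC)C[C@H](OC(C)=O)C1=C(CO[Si](C)(C)C(C)(C)C)C(=O)OC1 | intermediate
24 | dihydrofuran acetal | COC(OC)[C@]1(C)CC=C(O1)[C@@](C)(O[Si](CC)(CC)CC)C[C@H](OC(C)=O)C2=C(CO[Si](C)(C)C(C)(C)C)C(=O)OC2 | intermediate
25 | 2-(trimethylsilyloxy)furan from 24 (not isolated) | COC(OC)[C@]1(C)CC=C(O1)[C@@](C)(O[Si](CC)(CC)CC)C[C@H](OC(C)=O)c2coc(O[Si](C)(C)C)c2CO[Si](C)(C)C(C)(C)C | intermediate
26 | C5-methoxy macrocycle, C5/C6 epimers (not isolated) | COC1C2OC(=O)C(CO[Si](C)(C)C(C)(C)C)=C2[C@@H](OC(C)=O)C[C@](C)(O[Si](CC)(CC)CC)C2=CC[C@]1(C)O2 | intermediate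
27 | 13-O-TBS, 10-O-TES macrocycle | CC(C)(C)[Si](C)(C)OCC1=C2/C(=C\[C@]3(C)CC=C(O3)[C@@](C)(O[Si](CC)(CC)CC)C[C@@H]2OC(C)=O)OC1=O | intermediate
28 | 13-deacetyl target (10,13-diol, 8-acetate) | OCC1=C2/C(=C\[C@]3(C)CC=C(O3)[C@@](C)(O)C[C@@H]2OC(C)=O)OC1=O | intermediate
29 | CNP0144020.1 | CC(=O)OCC1=C2/C(=C\[C@]3(C)CC=C(O3)[C@@](C)(O)C[C@@H]2OC(C)=O)OC1=O | target

**Step count**
Total: 22 steps. Longest linear sequence: 14 steps (steps 3–8 then 15–22; the line 9–14 then 15–22 is equally long).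

**Steps most likely to fail, with fallbacks**

Step 15 (NHK coupling). The alkenylchromium from 19 has a β-acyloxy group and may fragment or react slowly. The fallback sets out from 11 and 19 and comes back at 21. Pinnick oxidation of 11 (NaClO2, NaH2PO4, 2-methyl-2-butene, t-BuOH/H2O) gives (3S,7S)-7-hydroxy-8,8-dimethoxy-3,7-dimethyl-3-(triethylsilyloxy)oct-4-ynoic acid F1, which EtSH, EDC and DMAP convert into the S-ethyl thioester F2. In parallel 19 is stannylated (Me3SnSnMe3, Pd(PPh3)4, dioxane, 80 °C) to 3-[(tert-butyldimethylsilyloxy)methyl]-4-(trimethylstannyl)furan-2(5H)-one F3. Base-free Liebeskind–Srogl acylation of F3 by F2 (Pd2(dba)3, tri(2-furyl)phosphine, copper(I) diphenylphosphinate, THF, 50 °C) gives ketone 21 directly, so steps 15 and 16 are bypassed.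

Step 17 (CBS reduction). The CH2 flank carries a quaternary carbon, so the size difference may be too small for high selectivity. The fallback sets out from 21 and comes back at 23. Luche reduction (NaBH4, CeCl3·7H2O, MeOH, −78 °C) gives 22 together with its separable (8R)-alcohol F4. 22 is acetylated as in step 18, and F4 is converted into the same acetate 23 by Mitsunobu inversion with acetic acid (PPh3, DIAD, AcOH, toluene, 0 °C), so the C8 configuration rests on SN2 inversion instead of on the reduction.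

Step 20 (medium-ring closure). The fallback sets out from 23 and comes back at 27, with the two ring closures in reverse order. The open-chain alkyne 23 is treated with TMSOTf/i-Pr2NEt at high dilution, then DBU, then citric acid in MeOH to cleave the transient tertiary TMS ether. The same acetal/silyloxyfuran condensation then gives the ten-membered cycloalkyne (4S,8S,10S,5E)-8-acetoxy-13-(tert-butyldimethylsilyloxy)-4-hydroxy-10-(triethylsilyloxy)germacra-5,7(11)-dien-1-yn-12,6-olide F5. Transannular Au(I)-catalysed 5-endo-dig hydroalkoxylation (Ph3PAuNTf2, CH2Cl2) then forms the ether bridge and gives 27.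

**Further compounds**
F1 | step 15 | (3S,7S)-7-hydroxy-8,8-dimethoxy-3,7-dimethyl-3-(triethylsilyloxy)oct-4-ynoic acid | COC(OC)[C@@](C)(O)CC#C[C@@](C)(O[Si](CC)(CC)CC)CC(=O)O
F2 | step 15 | S-ethyl (3S,7S)-7-hydroxy-8,8-dimethoxy-3,7-dimethyl-3-(triethylsilyloxy)oct-4-ynethioate | COC(OC)[C@@](C)(O)CC#C[C@@](C)(O[Si](CC)(CC)CC)CC(=O)SCC
F3 | step 15 | 3-[(tert-butyldimethylsilyloxy)methyl]-4-(trimethylstannyl)furan-2(5H)-one | C[Sn](C)(C)C1=C(CO[Si](C)(C)C(C)(C)C)C(=O)OC1
F4 | step 17 | (8R)-epimer of alcohol 22 | COC(OC)[C@@](C)(O)CC#C[C@@](C)(O[Si](CC)(CC)CC)C[C@@H](O)C1=C(CO[Si](C)(C)C(C)(C)C)C(=O)OC1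
F5 | step 20 | (4S,8S,10S,5E)-8-acetoxy-13-(tert-butyldimethylsilyloxy)-4-hydroxy-10-(triethylsilyloxy)germacra-5,7(11)-dien-1-yn-12,6-olide | CC(C)(C)[Si](C)(C)OCC1=C2/C(=C\[C@@](C)(O)CC#C[C@@](C)(O[Si](CC)(CC)CC)C[C@@H]2OC(C)=O)OC1=O
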